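**Retrosynthetic overview**

1. Feature: on ring A the oxygen-bearing C5 is bonded to the fusion carbon C4a, which carries the C4 carbonyl of ring C, and C8a on the other side of C4a bears the ring oxygen O1; an aryne across C4a–C5, polarised by the C8a oxygen, can accept an oxygen nucleophile at C5 and an acyl group at C4a.
2. Target ⇐ 5,7-bis-pivalate (methanolysis) ⇐ aryne annulation that forms C5–O from pivalate and C4a–C4 from a methyl ester tethered through O1; ring C is closed last, rings A and B come from the starting materials.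
3. Aryne precursor (ortho-silyl aryl triflate carrying an O1-linked (E)-β-aryloxy-α-methoxyacrylate) ⇐ Pd-catalysed C–O coupling of a crowded silylphenol with a β-ketoester enol triflate; the aryl triflate is installed after the coupling.
4. Ring A piece ⇐ 2-methoxybenzene-1,3-diol (C–H borylation/oxidation, ortho-bromination, retro-Brook silyl shift, steric differentiation of the two remaining oxygens); ring B piece ⇐ vanillic acid, prenyl bromide and methyl methoxyacetate.

Key step: step 13

**Remarks and assumptions**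

- Ring A is drawn from 2-methoxybenzene-1,3-diol. Its mirror plane through C2 and C5 makes the two ortho positions of phenol 4 equivalent, and the trimethylsilyl group later tells the two remaining oxygens apart by hindrance.
- The target has no stereocentre. Ketoester 17 is racemic and its centre disappears in step 9. Alkenes 18–21 must be (E), with the ester cis to the aryloxy (or triflyloxy) group, for ring closure.
- Compounds 1, 11, 12, 15 and 22 and all reagents are assumed to be commercial.

**Route**

Step 1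
Reactants: 1 2-methoxybenzene-1,3-diol
Product: 2 1,3-bis[(4-methoxybenzyl)oxy]-2-methoxybenzene
Conditions: 4-methoxybenzyl chloride, K2CO3, Bu4NI (cat.), DMF, 60 °C
Reagents that add atoms: 4-methoxybenzyl chloride, COc1ccc(CCl)cc1
Why: Williamson etherification of the two equivalent phenols gives ethers that survive organolithium chemistry and come off later by neutral hydrogenolysis, which the acid-sensitive aryl–silicon bond will need.

Step 2
Reactants: 2 1,3-bis[(4-methoxybenzyl)oxy]-2-methoxybenzene
Product: 4 3,5-bis[(4-methoxybenzyl)oxy]-4-methoxyphenol, via arylboronate 3 (not isolated)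
Conditions: [Ir(OMe)(cod)]2 (cat.), 4,4'-di-tert-butyl-2,2'-bipyridine, B2pin2, THF, 80 °C; then KHSO5 (as Oxone, 2KHSO5·KHSO4·K2SO4), acetone/H2O, rt
Reagents that add atoms: bis(pinacolato)diboron, CC1(C)OB(OC1(C)C)B1OC(C)(C)C(C)(C)O1 (boryl group of 3 only); potassium peroxymonosulfate, [K+].[O-]S(=O)(=O)OO (hydroxyl oxygen of 4)
Why: Sterically controlled iridium-catalysed C–H borylation takes the one C–H with no ortho substituent (C5 of the 1,2,3-trioxygenated ring; every C–H of the para-disubstituted benzyl rings has an ortho neighbour), and the arylboronate is oxidised to the phenol in the same pot.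

Step 3
Reactants: 4 3,5-bis[(4-methoxybenzyl)oxy]-4-methoxyphenol
Product: 5 2-bromo-3,5-bis[(4-methoxybenzyl)oxy]-4-methoxyphenol
Conditions: NBS (1.0 equiv), CH2Cl2, −78 to −40 °C
Reagents that add atoms: N-bromosuccinimide, O=C1CCC(=O)N1Br
Why: Electrophilic aromatic bromination of the free phenol goes ortho to the hydroxyl, and because the two ortho positions are equivalent by the mirror plane through C1 and C4, one equivalent of NBS at low temperature should give a single monobromide.

Step 4
Reactants: 5 2-bromo-3,5-bis[(4-methoxybenzyl)oxy]-4-methoxyphenol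
Product: 8 tert-butyl{3,5-bis[(4-methoxybenzyl)oxy]-4-methoxy-2-(trimethylsilyl)phenoxy}dimethylsilane, via trimethylsilyl ether 6 (not isolated), via lithium phenoxide 7 (not isolated)
Conditions: (Me3Si)2NH, THF, 65 °C, then concentrate; n-BuLi, THF, −78 °C; t-BuMe2SiOTf, −78 to 0 °C
Reagents that add atoms: hexamethyldisilazane, C[Si](C)(C)N[Si](C)(C)C (SiMe3 group); tert-butyldimethylsilyl trifluoromethanesulfonate, CC(C)(C)[Si](C)(C)OS(=O)(=O)C(F)(F)F (SiMe2tBu group)
Why: O-silylation, bromine–lithium exchange and 1,3 oxygen-to-carbon silyl migration (retro-Brook rearrangement) is the standard route to ortho-trimethylsilyl phenoxides, and the phenoxide is capped here as a silyl ether instead of a triflate so that no aryne precursor exists before the vinyl ether is in place.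

Step 5
Reactants: 8 tert-butyl{3,5-bis[(4-methoxybenzyl)oxy]-4-methoxy-2-(trimethylsilyl)phenoxy}dimethylsilane
Product: 9 5-[(tert-butyldimethylsilyl)oxy]-2-methoxy-4-(trimethylsilyl)benzene-1,3-diol
Conditions: H2 (1 atm), Pd/C, EtOAc, rt
Reagents that add atoms: none
Why: Catalytic hydrogenolysis cleaves both benzylic C–O bonds under neutral conditions that leave the aryl–SiMe3 bond and the aryl silyl ether untouched.

Step 6
Reactants: 9 5-[(tert-butyldimethylsilyl)oxy]-2-methoxy-4-(trimethylsilyl)benzene-1,3-diol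
Product: 10 5-[(tert-butyldimethylsilyl)oxy]-3-hydroxy-2-methoxy-4-(trimethylsilyl)phenyl 2,2-dimethylpropanoate
Conditions: pivaloyl chloride (1.05 equiv), pyridine, CH2Cl2, −20 to 0 °C
Reagents that add atoms: pivaloyl chloride, CC(C)(C)C(=O)Cl
Why: Sterically controlled O-acylation, since the hydroxyl flanked by methoxy and hydrogen is far more accessible to the bulky acyl chloride than the one wedged between methoxy and trimethylsilyl.

Step 7
Reactants: 11 vanillic acid (4-hydroxy-3-methoxybenzoic acid); 12 1-bromo-3-methylbut-2-ene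
Product: 14 3-methoxy-4-(3-methylbut-2-enyloxy)benzoic acid, via prenyl ester 13 (not isolated)
Conditions: K2CO3, DMF, rt; then NaOH, MeOH/H2O, 60 °C; dilute HCl to pH 3 at 0 °C
Reagents that add atoms: sodium hydroxide, [Na+].[OH-] (hydroxyl oxygen of the acid)
Why: Double O-alkylation (Williamson ether and ester formation) with the allylic bromide, followed by saponification of the prenyl ester in the same pot, leaves the base-stable aryl prenyl ether.

Step 8
Reactants: 14 3-methoxy-4-(3-methylbut-2-enyloxy)benzoic acid; 15 methyl methoxyacetate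
Product: 17 methyl 2-methoxy-3-[3-methoxy-4-(3-methylbut-2-enyloxy)phenyl]-3-oxopropanoate (racemic), via acyl imidazolide 16 (not isolated)
Conditions: CDI, THF, rt; added to 15 and LiN(SiMe3)2 (2.2 equiv), THF, −78 to −20 °C; aq. NH4Cl
Reagents that add atoms: 1,1'-carbonyldiimidazole, O=C(n1ccnc1)n1ccnc1 (imidazolyl group of 16 only)
Why: Crossed Claisen C-acylation of the preformed lithium ester enolate by the acyl imidazolide, with a second equivalent of base absorbing the acidic product, avoids acid chloride formation in the presence of the prenyl ether.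

Step 9
Reactants: 17 methyl 2-methoxy-3-[3-methoxy-4-(3-methylbut-2-enyloxy)phenyl]-3-oxopropanoate
Product: 18 methyl (E)-2-methoxy-3-[3-methoxy-4-(3-methylbut-2-enyloxy)phenyl]-3-(trifluoromethylsulfonyloxy)prop-2-enoate
Conditions: NaH, THF, 0 °C; PhNTf2, 0 °C to rt
Reagents that add atoms: N-phenylbis(trifluoromethanesulfonimide), O=S(=O)(N(c1ccccc1)S(=O)(=O)C(F)(F)F)C(F)(F)F
Why: O-triflation of the sodium enolate, whose six-membered chelate between enolate oxygen and ester carbonyl places the triflyloxy group cis to the ester, which is the (E) geometry needed later for ring closure.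

Step 10
Reactants: 10 5-[(tert-butyldimethylsilyl)oxy]-3-hydroxy-2-methoxy-4-(trimethylsilyl)phenyl 2,2-dimethylpropanoate; 18 methyl (E)-2-methoxy-3-[3-methoxy-4-(3-methylbut-2-enyloxy)phenyl]-3-(trifluoromethylsulfonyloxy)prop-2-enoate
Product: 19 methyl (E)-3-{5-[(tert-butyldimethylsilyl)oxy]-2-methoxy-3-(pivaloyloxy)-6-(trimethylsilyl)phenoxy}-2-methoxy-3-[3-methoxy-4-(3-methylbut-2-enyloxy)phenyl]prop-2-enoate
Conditions: Pd2(dba)3 (cat.), t-BuXPhos, K3PO4, toluene, 60 °C
Reagents that add atoms: none
Why: Palladium-catalysed C–O cross-coupling of a vinyl triflate with a phenol (Buchwald–Hartwig-type etherification), in which fast oxidative addition to the electron-poor enol triflate and reductive elimination driven by the bulky biarylphosphine should retain the alkene geometry and tolerate the two ortho substituents of the phenol.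

Step 11
Reactants: 19 methyl (E)-3-{5-[(tert-butyldimethylsilyl)oxy]-2-methoxy-3-(pivaloyloxy)-6-(trimethylsilyl)phenoxy}-2-methoxy-3-[3-methoxy-4-(3-methylbut-2-enyloxy)phenyl]prop-2-enoate
Product: 20 methyl (E)-3-[5-hydroxy-2-methoxy-3-(pivaloyloxy)-6-(trimethylsilyl)phenoxy]-2-methoxy-3-[3-methoxy-4-(3-methylbut-2-enyloxy)phenyl]prop-2-enoate
Conditions: Bu4NF, AcOH (1:1), THF, 0 °C
Reagents that add atoms: none
Why: Fluoride-mediated cleavage of the aryl silyl ether, buffered with acetic acid so that the phenoxide is protonated at once and neither the aryl–SiMe3 bond nor the pivalate is attacked.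

Step 12
Reactants: 20 methyl (E)-3-[5-hydroxy-2-methoxy-3-(pivaloyloxy)-6-(trimethylsilyl)phenoxy]-2-methoxy-3-[3-methoxy-4-(3-methylbut-2-enyloxy)phenyl]prop-2-enoate
Product: 21 methyl (E)-2-methoxy-3-[3-methoxy-4-(3-methylbut-2-enyloxy)phenyl]-3-[2-methoxy-3-(pivaloyloxy)-5-(trifluoromethylsulfonyloxy)-6-(trimethylsilyl)phenoxy]prop-2-enoate
Conditions: Tf2O, pyridine, CH2Cl2, −78 to 0 °C
Reagents that add atoms: trifluoromethanesulfonic anhydride, O=S(=O)(OS(=O)(=O)C(F)(F)F)C(F)(F)F
Why: O-sulfonylation of the ortho-silyl phenol with triflic anhydride completes the ortho-silyl aryl triflate only now, because under the basic coupling conditions an ortho-silyl phenoxide next to a triflate could shift silicon to oxygen and expel triflate.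

Step 13
Reactants: 21 methyl (E)-2-methoxy-3-[3-methoxy-4-(3-methylbut-2-enyloxy)phenyl]-3-[2-methoxy-3-(pivaloyloxy)-5-(trifluoromethylsulfonyloxy)-6-(trimethylsilyl)phenoxy]prop-2-enoate; 22 caesium pivalate
Product: 24 3,8-dimethoxy-2-[3-methoxy-4-(3-methylbut-2-enyloxy)phenyl]-4-oxo-4H-chromene-5,7-diyl bis(2,2-dimethylpropanoate), via aryne 23 (not isolated)
Conditions: CsF, CsO2CC(CH3)3 (22), [(CH3)3CCO]2O, 18-crown-6, THF, 65 °C
Reagents that add atoms: none
Why: Proposed new method: fluoride attacks the C–SiMe3 group of 21 and triflate leaves from the neighbouring carbon, giving aryne 23 across C4a–C5; the inductively withdrawing vinyl ether oxygen on C8a distorts the aryne so that pivalate adds to the distal carbon C5 and the negative charge builds on C4a, next to that oxygen. The C4a aryl anion then attacks the methyl ester, held cis to the aryloxy group on the (E)-alkene, in a 6-exo-trig anionic acyl substitution that forms C4a–C4, expels methoxide and closes the pyranone ring C directly as the 4H-chromen-4-one. The closest known reaction types are the insertion of arynes into the C–O bond of carboxylic acids (carboxylate addition, then acyl capture of the aryl anion) and the xanthone synthesis from arynes and salicylate esters (oxygen addition, then intramolecular acylation by an ester). No stereocentre is formed. The step needs addition at C5, secured by the C8a oxygen, and capture by the tethered ester instead of four-membered attack on the new pivalate carbonyl, secured by ring size and the tert-butyl group, while the aprotic medium keeps the aryl anion from being protonated. Pivalic anhydride converts the liberated methoxide into methyl pivalate and pivalate, so that no alkoxide or phenoxide competes for the aryne.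

Step 14
Reactants: 24 3,8-dimethoxy-2-[3-methoxy-4-(3-methylbut-2-enyloxy)phenyl]-4-oxo-4H-chromene-5,7-diyl bis(2,2-dimethylpropanoate)
Product: 25 5,7-dihydroxy-3,8-dimethoxy-2-[3-methoxy-4-(3-methylbut-2-enyloxy)phenyl]-4H-chromen-4-one
Conditions: K2CO3 (2 equiv), MeOH, rt
Reagents that add atoms: none
Why: Base-catalysed transesterification (methanolysis) of the two aryl pivalates releases the phenols without touching the prenyl ether or the chromone.

**Compound list**

1 | 2-methoxybenzene-1,3-diol | COc1c(O)cccc1O | starting material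
2 | 1,3-bis[(4-methoxybenzyl)oxy]-2-methoxybenzene | COc1c(OCc2ccc(OC)cc2)cccc1OCc1ccc(OC)cc1 | intermediate
3 | 2-{3,5-bis[(4-methoxybenzyl)oxy]-4-methoxyphenyl}-4,4,5,5-tetramethyl-1,3,2-dioxaborolane | COc1c(OCc2ccc(OC)cc2)cc(B2OC(C)(C)C(C)(C)O2)cc1OCc1ccc(OC)cc1 | intermediate (not isolated)
4 | 3,5-bis[(4-methoxybenzyl)oxy]-4-methoxyphenol | COc1c(OCc2ccc(OC)cc2)cc(O)cc1OCc1ccc(OC)cc1 | intermediate
5 | 2-bromo-3,5-bis[(4-methoxybenzyl)oxy]-4-methoxyphenol | COc1c(OCc2ccc(OC)cc2)cc(O)c(Br)c1OCc1ccc(OC)cc1 | intermediate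
6 | {2-bromo-3,5-bis[(4-methoxybenzyl)oxy]-4-methoxyphenoxy}trimethylsilane | COc1c(OCc2ccc(OC)cc2)cc(O[Si](C)(C)C)c(Br)c1OCc1ccc(OC)cc1 | intermediate (not isolated)
7 | lithium 3,5-bis[(4-methoxybenzyl)oxy]-4-methoxy-2-(trimethylsilyl)phenoxide | [Li+].COc1c(OCc2ccc(OC)cc2)cc([O-])c([Si](C)(C)C)c1OCc1ccc(OC)cc1 | intermediate (not isolated)
8 | tert-butyl{3,5-bis[(4-methoxybenzyl)oxy]-4-methoxy-2-(trimethylsilyl)phenoxy}dimethylsilane | COc1c(OCc2ccc(OC)cc2)cc(O[Si](C)(C)C(C)(C)C)c([Si](C)(C)C)c1OCc1ccc(OC)cc1 | intermediate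
9 | 5-[(tert-butyldimethylsilyl)oxy]-2-methoxy-4-(trimethylsilyl)benzene-1,3-diol | COc1c(O)cc(O[Si](C)(C)C(C)(C)C)c([Si](C)(C)C)c1O | intermediate
10 | 5-[(tert-butyldimethylsilyl)oxy]-3-hydroxy-2-methoxy-4-(trimethylsilyl)phenyl 2,2-dimethylpropanoate | COc1c(OC(=O)C(C)(C)C)cc(O[Si](C)(C)C(C)(C)C)c([Si](C)(C)C)c1O | intermediate
11 | vanillic acid (4-hydroxy-3-methoxybenzoic acid) | COc1cc(C(=O)O)ccc1O | starting material
12 | 1-bromo-3-methylbut-2-ene | CC(C)=CCBr | starting material
13 | 3-methylbut-2-enyl 3-methoxy-4-(3-methylbut-2-enyloxy)benzoate | COc1cc(C(=O)OCC=C(C)C)ccc1OCC=C(C)C | intermediate (not isolated)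
14 | 3-methoxy-4-(3-methylbut-2-enyloxy)benzoic acid | COc1cc(C(=O)O)ccc1OCC=C(C)C | intermediate
15 | methyl methoxyacetate | COCC(=O)OC | starting material
16 | (1H-imidazol-1-yl)[3-methoxy-4-(3-methylbut-2-enyloxy)phenyl]methanone | COc1cc(C(=O)n2ccnc2)ccc1OCC=C(C)C | intermediate (not isolated)
17 | methyl 2-methoxy-3-[3-methoxy-4-(3-methylbut-2-enyloxy)phenyl]-3-oxopropanoate (racemic) | COC(=O)C(OC)C(=O)c1ccc(OCC=C(C)C)c(OC)c1 | intermediate
18 | methyl (E)-2-methoxy-3-[3-methoxy-4-(3-methylbut-2-enyloxy)phenyl]-3-(trifluoromethylsulfonyloxy)prop-2-enoate | COC(=O)/C(OC)=C(\OS(=O)(=O)C(F)(F)F)c1ccc(OCC=C(C)C)c(OC)c1 | intermediate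
19 | methyl (E)-3-{5-[(tert-butyldimethylsilyl)oxy]-2-methoxy-3-(pivaloyloxy)-6-(trimethylsilyl)phenoxy}-2-methoxy-3-[3-methoxy-4-(3-methylbut-2-enyloxy)phenyl]prop-2-enoate | COC(=O)/C(OC)=C(\Oc1c(OC)c(OC(=O)C(C)(C)C)cc(O[Si](C)(C)C(C)(C)C)c1[Si](C)(C)C)c1ccc(OCC=C(C)C)c(OC)c1 | intermediate
20 | methyl (E)-3-[5-hydroxy-2-methoxy-3-(pivaloyloxy)-6-(trimethylsilyl)phenoxy]-2-methoxy-3-[3-methoxy-4-(3-methylbut-2-enyloxy)phenyl]prop-2-enoate | COC(=O)/C(OC)=C(\Oc1c(OC)c(OC(=O)C(C)(C)C)cc(O)c1[Si](C)(C)C)c1ccc(OCC=C(C)C)c(OC)c1 | intermediate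
21 | methyl (E)-2-methoxy-3-[3-methoxy-4-(3-methylbut-2-enyloxy)phenyl]-3-[2-methoxy-3-(pivaloyloxy)-5-(trifluoromethylsulfonyloxy)-6-(trimethylsilyl)phenoxy]prop-2-enoate | COC(=O)/C(OC)=C(\Oc1c(OC)c(OC(=O)C(C)(C)C)cc(OS(=O)(=O)C(F)(F)F)c1[Si](C)(C)C)c1ccc(OCC=C(C)C)c(OC)c1 | intermediate (key-step precursor)
22 | caesium pivalate | [Cs+].[O-]C(=O)C(C)(C)C | starting material
23 | methyl (E)-3-[5,6-didehydro-2-methoxy-3-(pivaloyloxy)phenoxy]-2-methoxy-3-[3-methoxy-4-(3-methylbut-2-enyloxy)phenyl]prop-2-enoate (aryne) | COC(=O)/C(OC)=C(\OC1=C(OC)C(OC(=O)C(C)(C)C)=CC#C1)c1ccc(OCC=C(C)C)c(OC)c1 | intermediate (not isolated)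
24 | 3,8-dimethoxy-2-[3-methoxy-4-(3-methylbut-2-enyloxy)phenyl]-4-oxo-4H-chromene-5,7-diyl bis(2,2-dimethylpropanoate) | COc1cc(-c2oc3c(OC)c(OC(=O)C(C)(C)C)cc(OC(=O)C(C)(C)C)c3c(=O)c2OC)ccc1OCC=C(C)C | intermediate (key-step product)
25 | 5,7-dihydroxy-3,8-dimethoxy-2-[3-methoxy-4-(3-methylbut-2-enyloxy)phenyl]-4H-chromen-4-one | COc1cc(-c2oc3c(OC)c(O)cc(O)c3c(=O)c2OC)ccc1OCC=C(C)C | target

**Step count**

Total: 14 steps. Longest linear sequence: 11 steps (steps 1–6, then 10–14); the ring B branch is steps 7–9.

**Steps most likely to fail**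

1. Step 13 (proposed new method). The C4a aryl anion may be protonated before it reaches the ester, may shift the new pivaloyl group through the four-membered pathway, or the aryne may be taken by fluoride or by liberated methoxide; an alkene that has isomerised cannot close at all. Fallback by known chemistry, in which the C5 oxygen is kept from the start and ring C is closed by an aryllithium: it sets out from 10. Ipso-bromodesilylation with NBS in MeCN at 0 °C replaces the trimethylsilyl group and should give 4-bromo-5-[(tert-butyldimethylsilyl)oxy]-3-hydroxy-2-methoxyphenyl 2,2-dimethylpropanoate F1. Coupling with 18 under the conditions of step 10 should give methyl (E)-3-{2-bromo-3-[(tert-butyldimethylsilyl)oxy]-6-methoxy-5-(pivaloyloxy)phenoxy}-2-methoxy-3-[3-methoxy-4-(3-methylbut-2-enyloxy)phenyl]prop-2-enoate F2, the hindered electron-rich aryl bromide being far slower toward zerovalent palladium than the enol triflate. Bromine–lithium exchange with t-BuLi in THF at −100 °C and Parham cyclisation of the aryllithium onto the methyl ester, which at this temperature should outrun silyl migration, would give 5-[(tert-butyldimethylsilyl)oxy]-3,8-dimethoxy-2-[3-methoxy-4-(3-methylbut-2-enyloxy)phenyl]-4-oxo-4H-chromen-7-yl 2,2-dimethylpropanoate F3. K2CO3 in MeOH then removes the pivalate and the phenolic silyl ether, and the fallback comes back to the route at 25.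

2. Step 10. Reductive elimination from a palladium phenoxide crowded by the ortho methoxy and trimethylsilyl groups may be slow, so that transfer of the triflyl group to the phenoxide, loss of alkene geometry or ionisation of the prenyl ether by zerovalent palladium compete. Fallback by metal-free nucleophilic vinylic substitution: it sets out from 17, which with Ph3PCl2 and Et3N in CH2Cl2 should give methyl 3-chloro-2-methoxy-3-[3-methoxy-4-(3-methylbut-2-enyloxy)phenyl]prop-2-enoate F4 (either alkene isomer serves, since the addition intermediate is a rotatable ester enolate). The caesium phenoxide of 10 (Cs2CO3, DMF, 50 °C) displaces chloride by conjugate addition–elimination; the isomer with the ester cis to the aryloxy group is separated and the other re-equilibrated with catalytic phenoxide, and the fallback comes back at 19.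

3. Step 4. The one-pot sequence may stall through incomplete silyl migration, protonation or butylation of the aryllithium, or sluggish O-silylation of the crowded phenoxide. Fallback by directed ortho-metalation, which also bypasses step 3: it sets out from 4, which with ClC(O)NEt2 and NaH in THF should give 3,5-bis[(4-methoxybenzyl)oxy]-4-methoxyphenyl diethylcarbamate F5. Lithiation with s-BuLi/TMEDA at −78 °C between the carbamate and the neighbouring ether, then quench with Me3SiCl, would give 3,5-bis[(4-methoxybenzyl)oxy]-4-methoxy-2-(trimethylsilyl)phenyl diethylcarbamate F6. Reductive removal of the carbamate with LiAlH4 in THF at 0 °C would give 3,5-bis[(4-methoxybenzyl)oxy]-4-methoxy-2-(trimethylsilyl)phenol F7, and t-BuMe2SiOTf with 2,6-lutidine brings the fallback back at 8.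

**Further compounds**

F1 | step 13 | 4-bromo-5-[(tert-butyldimethylsilyl)oxy]-3-hydroxy-2-methoxyphenyl 2,2-dimethylpropanoate | COc1c(OC(=O)C(C)(C)C)cc(O[Si](C)(C)C(C)(C)C)c(Br)c1O
F2 | step 13 | methyl (E)-3-{2-bromo-3-[(tert-butyldimethylsilyl)oxy]-6-methoxy-5-(pivaloyloxy)phenoxy}-2-methoxy-3-[3-methoxy-4-(3-methylbut-2-enyloxy)phenyl]prop-2-enoate | COC(=O)/C(OC)=C(\Oc1c(OC)c(OC(=O)C(C)(C)C)cc(O[Si](C)(C)C(C)(C)C)c1Br)c1ccc(OCC=C(C)C)c(OC)c1
F3 | step 13 | 5-[(tert-butyldimethylsilyl)oxy]-3,8-dimethoxy-2-[3-methoxy-4-(3-methylbut-2-enyloxy)phenyl]-4-oxo-4H-chromen-7-yl 2,2-dimethylpropanoate | COc1cc(-c2oc3c(OC)c(OC(=O)C(C)(C)C)cc(O[Si](C)(C)C(C)(C)C)c3c(=O)c2OC)ccc1OCC=C(C)C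
F4 | step 10 | methyl 3-chloro-2-methoxy-3-[3-methoxy-4-(3-methylbut-2-enyloxy)phenyl]prop-2-enoate (alkene isomers) | COC(=O)C(OC)=C(Cl)c1ccc(OCC=C(C)C)c(OC)c1
F5 | step 4 | 3,5-bis[(4-methoxybenzyl)oxy]-4-methoxyphenyl diethylcarbamate | CCN(CC)C(=O)Oc1cc(OCc2ccc(OC)cc2)c(OC)c(OCc2ccc(OC)cc2)c1
F6 | step 4 | 3,5-bis[(4-methoxybenzyl)oxy]-4-methoxy-2-(trimethylsilyl)phenyl diethylcarbamate | CCN(CC)C(=O)Oc1cc(OCc2ccc(OC)cc2)c(OC)c(OCc2ccc(OC)cc2)c1[Si](C)(C)C
F7 | step 4 | 3,5-bis[(4-methoxybenzyl)oxy]-4-methoxy-2-(trimethylsilyl)phenol | COc1c(OCc2ccc(OC)cc2)cc(O)c([Si](C)(C)C)c1OCc1ccc(OC)cc1
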